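(All runs stem from a simulated flask with made-up constants; noise was put on by code.)

**Small charge.** A small charge of enzyme, 2.3 µM in the summer run, leaves 46% of the substrate at 3.00 d. The dusk run, with 17 µM, is down to 8% by then, and its target has passed a maximum.

in all of them: substrate 20 mM
- summer: enzyme 2.3 µM (in portions, 2); run made earlier; portions every 50 min
- dusk: enzyme 17 µM (in portions, 2); run made earlier; portions every 50 min
- epsilon: enzyme 3.0 µM (in portions, 2); the portions of enzyme follow each other after 50 min, the first at the start; time 3.0 d
- theta: enzyme 6.0 µM (in portions, 2); the portions of enzyme follow each other after 50 min, the first at the start; time 3.0 d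
- zeta: enzyme 12 µM (in portions, 2); the portions of enzyme follow each other after 50 min, the first at the start; time 3.0 d
- delta: enzyme 25 µM (in portions, 2); the portions of enzyme follow each other after 50 min, the first at the start; time 3.0 d

- summer (time / d: target / %, substrate / %): 0.167: 2, 98; 0.500: 10, 91; 0.833: 14, 85; 1.25: 24, 75; 1.67: 28, 69; 2.50: 44, 53; 3.00: 48, 46
- dusk (time / d: target / %, substrate / %): 0.167: 13, 89; 0.500: 25, 70; 0.833: 41, 56; 1.25: 56, 37; 1.67: 64, 24; 2.50: 49, 11; 3.00: 34, 8

(standard deviation of a reading: 1.5 percentage points)

- "hardly changes" means that all values lie within two and a half points (for a concentration: within two and a half percent of the largest)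
- a step back or a flat step of under half a point counts as no turn

1. amount of target at the end, in percent of the substrate charged for epsilon, theta, zeta, delta, in this order
2. how the row runs (rises all the way / falls all the way / rises, then falls / falls, then rises / hardly changes)

**The ladder.** The first rung is the feeding: the mean life of substrate in dusk is 1.17 d, and the portions stand 50 min apart, far shorter, so I count each run as one charge. That life replaces a curve by one mean constant, and the error shows at 0.833 d: it gives 49.1% where dusk reads 56%. Next comes the fall of target in dusk, with a life of 1.37 d between the last two readings. At dusk's last reading target and substrate sum to 42.0%, so material has left for a form not read. The last rung is substrate in summer, with a mean life of 3.86 d, longer than the run, and summer still sums to 94.0% at its end.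

**One clock.** Dusk has 7.39 times the enzyme of summer, but its substrate goes 3.30 times as fast, and the square root of that enzyme ratio is 2.72, so my own reckoning takes the rate as the square root of enzyme. That gives the dusk time, the run's time multiplied by the square root of its enzyme over dusk's enzyme, which is the moment of the dusk run taken to show the same flask. For delta it is 3.64 d. Summer's end lands at 1.10 d, where dusk's neighbouring readings, 56% and 37%, bracket summer's 46%. The other flasks end at 1.26 d for epsilon, 1.78 d for theta and 2.52 d for zeta. I therefore read target near 56% for epsilon, just under 64% for theta and near 49% for zeta. Delta lies past dusk's last reading, so I place it under 34%.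

**The forecast.** It gives 54%, 64%, 49% and 20%, a row that rises, then falls, on the grounds that “each run should follow one common curve on a scaled time”. Its power is 0.52 and mine is 0.5, and it commits to a number for delta where I give a ceiling.

**The flask.** The row is 54.7%, 62.7%, 47.7%, 25.4%, and it rises, then falls. Delta stands 5.4 percentage points above the forecast.

    substrate + enzyme ⇌ complex (K = 400 /M, k = 4.70 × 10⁶ /M/h)
    complex ⇌ enzyme + target (K = 0.0150 M, k = 570 /h)
    target + enzyme ⇌ isomer of the product + enzyme, rate k3*[enzyme]*[target] forward; the back reaction follows from the equilibrium constant (K = 3.40, k = 39000 /M/h)
    2 complex ⇌ resting dimer, settled at all times (K = 1.20 × 10⁷ /M)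

**One reason.** Delta at 1.50 d has a dusk time of 1.82 d, close to theta's 1.78 d at its end, and the two flasks hold 62.3% and 62.7% of target. Delta then runs on to 3.64 d, and the loss on that stretch is the turning of target into isomer of the product. Without that step, delta ends at 85.6% of target instead of 25.4%.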